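**Plan**

- Retrosynthesis: the side-chain methyl centre comes from asymmetric hydrogenation of a 2-substituted acrylic acid, and the side chain–cyclohexane bond from an allyl–vinyl Stille coupling. The cyclohexane and the δ-lactone come together from one ester-tethered intramolecular Diels–Alder reaction. In the 6-oxabicyclo[3.2.1]octan-3-one, the bonds C7–C1 and C2–CH2O come from a Prins cyclisation–pinacol shift.
- Enabling feature: the ether oxygen O6 (on C5) is 1,3 to the ketone carbon C3, and C3 is flanked by the quaternary C2 next to bridgehead C1. O6 and a tertiary alkoxide on C3 can therefore hold the ring CH2 (C7) as a six-membered 1,3-dioxane beside a C1=C2 alkene. Ionisation passes C7 from oxygen to C1, so the oxolane O6–C7–C1–C8–C5 arises by contraction of the six-membered acetal ring, while a C3 substituent shifts to C2 and C3 becomes the ketone.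
- Forward order: cyclohexadienone → hydroxy-enone → 2-allyl enone → tertiary carbinol → 1,3-dioxane → key step (oxolane, quaternary carbon, ketone) → diene and dienophile → Diels–Alder (cyclohexene and lactone) → side chain → two hydrogenations.
- Stereochemistry: a Cu-catalysed asymmetric borylation sets the carbinol carbon. It directs the carbonyl addition, and that configuration is passed to the quaternary carbon by the suprafacial 1,2-shift. The (E,E)-diene/endo Diels–Alder sets the ring fusion and the allylic ester, which is replaced with inversion. A Ru catalyst sets the last centre.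

Key step: step 7

Remark: 4,4-dimethylcyclohexa-2,5-dien-1-one, tributyl{[(4-methoxybenzyl)oxy]methyl}stannane and tert-butyl 2-(tributylstannyl)acrylate are taken as purchasable; each is otherwise one known step from a catalogue compound.

**Route**

Step 1
Reactants: 1 4,4-dimethylcyclohexa-2,5-dien-1-one
Product: 3 (5S)-5-hydroxy-4,4-dimethylcyclohex-2-en-1-one, via boronate 2 (not isolated)
Conditions: B2pin2 (1.05 equiv), CuCl (5 mol%), DTBM-SEGPHOS (6 mol%, antipode to be matched to the 5S product), NaOtBu (10 mol%), MeOH (2 equiv), THF, 0 °C; then NaBO3·4H2O, THF/H2O, rt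
Reagents that add atoms: bis(pinacolato)diboron CC1(C)OB(OC1(C)C)B1OC(C)(C)C(C)(C)O1 (boron of 2); sodium perborate [Na+].[O-]OB=O (hydroxyl oxygen of 3)
Why: Copper-catalysed enantioselective conjugate borylation desymmetrises the prochiral dienone by adding the Cu–Bpin species to one enantiotopic enone face, and perborate oxidation of the C–B bond with retention should give the (5S)-alcohol, the centre from which the bicyclic core is relayed.

Step 2
Reactants: 3 (5S)-5-hydroxy-4,4-dimethylcyclohex-2-en-1-one
Product: 4 (5S)-4,4-dimethyl-5-(triethylsilyloxy)cyclohex-2-en-1-one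
Conditions: Et3SiCl, imidazole, DMF, 0 °C to rt
Reagents that add atoms: chlorotriethylsilane CC[Si](Cl)(CC)CC
Why: Silyl ether protection of the secondary alcohol masks it for the coupling steps, removes its ability to direct the later carbonyl addition and suppresses β-elimination back to the dienone.

Step 3
Reactants: 4 (5S)-4,4-dimethyl-5-(triethylsilyloxy)cyclohex-2-en-1-one
Product: 5 (5S)-2-iodo-4,4-dimethyl-5-(triethylsilyloxy)cyclohex-2-en-1-one
Conditions: I2, pyridine, CH2Cl2, 0 °C to rt
Reagents that add atoms: iodine II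
Why: α-Iodination of the enone by the pyridine-mediated conjugate addition–iodination–elimination sequence gives the 2-iodoenone needed for cross-coupling.

Step 4
Reactants: 5 (5S)-2-iodo-4,4-dimethyl-5-(triethylsilyloxy)cyclohex-2-en-1-one
Product: 6 (5S)-2-allyl-4,4-dimethyl-5-(triethylsilyloxy)cyclohex-2-en-1-one
Conditions: allylSnBu3, Pd2(dba)3 (2.5 mol%), AsPh3, CuI, NMP, rt to 40 °C
Reagents that add atoms: allyltributylstannane C=CC[Sn](CCCC)(CCCC)CCCC
Why: Stille coupling of the α-iodoenone with the allylstannane installs the three-carbon chain that later becomes part of the diene.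

Step 5
Reactants: 6 (5S)-2-allyl-4,4-dimethyl-5-(triethylsilyloxy)cyclohex-2-en-1-one
Product: 8 (1R,5S)-2-allyl-1-{[(4-methoxybenzyl)oxy]methyl}-4,4-dimethylcyclohex-2-ene-1,5-diol, via lithium alkoxide 7 (not isolated)
Conditions: PMBOCH2SnBu3, n-BuLi, THF, −78 °C; then 6, −78 °C; then Bu4NF, THF, 0 °C
Reagents that add atoms: tributyl{[(4-methoxybenzyl)oxy]methyl}stannane CCCC[Sn](CCCC)(CCCC)COCc1ccc(OC)cc1
Why: Tin–lithium exchange gives the α-alkoxymethyllithium, which should add 1,2 to the enone carbonyl axially and trans to the silyloxy group (1,3-induction in the half-chair, new tertiary hydroxyl cis to the C5 oxygen), and fluoride then frees the secondary alcohol.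

Step 6
Reactants: 8 (1R,5S)-2-allyl-1-{[(4-methoxybenzyl)oxy]methyl}-4,4-dimethylcyclohex-2-ene-1,5-diol
Product: 9 (1S,5R)-6-allyl-5-{[(4-methoxybenzyl)oxy]methyl}-8,8-dimethyl-2,4-dioxabicyclo[3.3.1]non-6-ene
Conditions: CH2Br2, NaH, DMF, 0 °C to rt
Reagents that add atoms: dibromomethane BrCBr
Why: Double Williamson alkylation of the cis-1,3-diol with dibromomethane closes the six-membered methylene acetal (1,3-dioxane) that stores the future ring CH2 on the two oxygens.

Step 7
Reactants: 9 (1S,5R)-6-allyl-5-{[(4-methoxybenzyl)oxy]methyl}-8,8-dimethyl-2,4-dioxabicyclo[3.3.1]non-6-ene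
Product: 12 (1S,2S,5S)-2-allyl-2-{[(4-methoxybenzyl)oxy]methyl}-8,8-dimethyl-6-oxabicyclo[3.2.1]octan-3-one, via oxocarbenium stannate 10 (not isolated), via bridged carbocation 11 (not isolated)
Conditions: SnCl4 (1.2 equiv), CH2Cl2, −78 to −40 °C; aq. NaHCO3
Reagents that add atoms: none
Why: Proposed new method: SnCl4 cleaves the acetal C–O bond of the tertiary oxygen to give the oxocarbenium stannate 10, whose O=CH2 carbon, held on the C1 oxygen, attacks the ring alkene at C7 (5-exo-trig with respect to the alkene) to close the oxolane and give the tertiary cation 11, which is quenched by 1,2-shift of the alkoxymethyl group from the neighbouring stannyloxy carbon (pinacol step) so that the ketone appears. The closest known reaction type is the Prins cyclisation–pinacol rearrangement of cyclic acetals of allylic diols to acyl-oxolanes; here the acetal is the 1,3-dioxane of a 1,3-diol and the product is bridged, so the six-membered acetal ring contracts to the five-membered oxolane by transfer of its CH2 from oxygen to carbon. The new bridgehead centre is fixed by the tether, since the CH2 can only be delivered on the face of the C1 oxygen, and the quaternary centre is fixed by the suprafacial shift of the CH2OPMB group, which lies anti to the alkoxide on the carbinol carbon set in step 5. The step needs attack at the alkene carbon remote from the carbinol, which the tertiary cation and the five-membered ring favour over a secondary cation and a six-membered ring, and it needs migration of the exocyclic CH2OPMB group and not of the ring CH2, whose shift would give a strained 2-oxabicyclo[2.2.1]heptane; both acetal openings are reversible and only the productive one has an exit.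

Step 8
Reactants: 12 (1S,2S,5S)-2-allyl-2-{[(4-methoxybenzyl)oxy]methyl}-8,8-dimethyl-6-oxabicyclo[3.2.1]octan-3-one
Product: 13 (1S,2S,5S)-2-allyl-2-(hydroxymethyl)-8,8-dimethyl-6-oxabicyclo[3.2.1]octan-3-one
Conditions: DDQ, CH2Cl2/pH 7 buffer, 0 °C
Reagents that add atoms: none
Why: Oxidative cleavage of the p-methoxybenzyl ether by DDQ (hydride abstraction, hydrolysis of the oxocarbenium ion) frees the primary alcohol without touching the alkene, the ketone or the cyclic ether.

Step 9
Reactants: 13 (1S,2S,5S)-2-allyl-2-(hydroxymethyl)-8,8-dimethyl-6-oxabicyclo[3.2.1]octan-3-one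
Product: 14 (2E)-4-[(1S,2S,5S)-2-(hydroxymethyl)-8,8-dimethyl-3-oxo-6-oxabicyclo[3.2.1]octan-2-yl]but-2-enal
Conditions: crotonaldehyde (5 equiv), second-generation Hoveyda–Grubbs catalyst (5 mol%), CH2Cl2, 40 °C
Reagents that add atoms: (E)-crotonaldehyde C/C=C/C=O
Why: Olefin cross-metathesis of the terminal allyl group with crotonaldehyde should give the (E)-enal, the thermodynamically favoured isomer.

Step 10
Reactants: 14 (2E)-4-[(1S,2S,5S)-2-(hydroxymethyl)-8,8-dimethyl-3-oxo-6-oxabicyclo[3.2.1]octan-2-yl]but-2-enal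
Product: 15 {(1S,2S,5S)-2-[(1E,3E)-4-(acryloyloxy)buta-1,3-dien-1-yl]-8,8-dimethyl-3-oxo-6-oxabicyclo[3.2.1]octan-2-yl}methyl acrylate
Conditions: acryloyl chloride (2.5 equiv), Et3N, DMAP (cat.), BHT, CH2Cl2, −20 °C to rt
Reagents that add atoms: acryloyl chloride C=CC(Cl)=O
Why: Acylation of the alcohol and O-acylation of the vinylogous enolate of the enal (dienol ester formation) install in one operation the tethered dienophile and the (1E,3E)-1-acyloxydiene, whose ester oxygen is the later leaving group.

Step 11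
Reactants: 15 {(1S,2S,5S)-2-[(1E,3E)-4-(acryloyloxy)buta-1,3-dien-1-yl]-8,8-dimethyl-3-oxo-6-oxabicyclo[3.2.1]octan-2-yl}methyl acrylate
Product: 16 8,8-dimethyl-1',3-dioxo-5',6'-didehydro-octahydro-1'H-spiro[6-oxabicyclo[3.2.1]octane-2,4'-isochromen]-7'-yl acrylate (cis-fused lactone; 4a'-H, 8a'-H and 7'-H on one face)
Conditions: toluene (0.01 M), BHT, 110 °C
Reagents that add atoms: none
Why: Intramolecular Diels–Alder reaction with the dienophile carbonyl inside the ester tether: the endo transition state should give the cis-fused δ-lactone, the (E,E)-diene places the acyloxy group cis to the spiro carbon, and the diene should add on the face of the spiro centre that keeps it next to the flat ketone carbon and away from the CH flanked by CMe2.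

Step 12
Reactants: 16 8,8-dimethyl-1',3-dioxo-5',6'-didehydro-octahydro-1'H-spiro[6-oxabicyclo[3.2.1]octane-2,4'-isochromen]-7'-yl acrylate
Product: 17 tert-butyl 2-[8,8-dimethyl-1',3-dioxo-5',6'-didehydro-octahydro-1'H-spiro[6-oxabicyclo[3.2.1]octane-2,4'-isochromen]-7'-yl]acrylate (7'-H now trans to 4a'-H and 8a'-H)
Conditions: tert-butyl 2-(tributylstannyl)acrylate, Pd2(dba)3 (5 mol%), LiCl, DMF, 50 °C
Reagents that add atoms: tert-butyl 2-(tributylstannyl)acrylate C=C(C(=O)OC(C)(C)C)[Sn](CCCC)(CCCC)CCCC
Why: Stille coupling of an allylic ester with a vinylstannane: ionisation anti to the acrylate, then transmetalation and reductive elimination on the palladium face, give net inversion at the less hindered allyl terminus, so the side-chain carbon should end trans to the spiro carbon and to the lactone carbonyl.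

Step 13
Reactants: 17 tert-butyl 2-[8,8-dimethyl-1',3-dioxo-5',6'-didehydro-octahydro-1'H-spiro[6-oxabicyclo[3.2.1]octane-2,4'-isochromen]-7'-yl]acrylate
Product: 18 2-[8,8-dimethyl-1',3-dioxo-5',6'-didehydro-octahydro-1'H-spiro[6-oxabicyclo[3.2.1]octane-2,4'-isochromen]-7'-yl]acrylic acid
Conditions: CF3CO2H, CH2Cl2, 0 °C to rt
Reagents that add atoms: none
Why: Acid-mediated cleavage of the tert-butyl ester through the tert-butyl cation frees the acrylic acid without base, which the lactone α-centre and the β-alkoxy ketone would not tolerate.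

Step 14
Reactants: 18 2-[8,8-dimethyl-1',3-dioxo-5',6'-didehydro-octahydro-1'H-spiro[6-oxabicyclo[3.2.1]octane-2,4'-isochromen]-7'-yl]acrylic acid
Product: 19 (2R)-2-[8,8-dimethyl-1',3-dioxo-5',6'-didehydro-octahydro-1'H-spiro[6-oxabicyclo[3.2.1]octane-2,4'-isochromen]-7'-yl]propanoic acid
Conditions: H2 (20 bar), RuCl2[(R)-DTBM-SEGPHOS](DMF)n (1 mol%), MeOH, rt
Reagents that add atoms: none
Why: Carboxylate-directed asymmetric hydrogenation of the 2-substituted acrylic acid should set the (R)-methyl centre under catalyst control, as for 2-arylpropanoic acids and ring-substituted acrylic acids, and should leave the ring alkene and the ketone.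

Step 15
Reactants: 19 (2R)-2-[8,8-dimethyl-1',3-dioxo-5',6'-didehydro-octahydro-1'H-spiro[6-oxabicyclo[3.2.1]octane-2,4'-isochromen]-7'-yl]propanoic acid
Product: 20 CNP0152427.1, (2R)-2-[(1S,2S,4a'R,5S,7'R,8a'S)-8,8-dimethyl-1',3-dioxooctahydro-1'H-spiro[6-oxabicyclo[3.2.1]octane-2,4'-isochromen]-7'-yl]propanoic acid
Conditions: H2 (1 atm), Pd/C, EtOAc, rt
Reagents that add atoms: none
Why: Heterogeneous hydrogenation of the remaining cis-disubstituted ring alkene, which creates no stereocentre, should give the target.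

**Compound list**

1 | 4,4-dimethylcyclohexa-2,5-dien-1-one | CC1(C)C=CC(=O)C=C1 | starting material
2 | (5S)-4,4-dimethyl-5-(4,4,5,5-tetramethyl-1,3,2-dioxaborolan-2-yl)cyclohex-2-en-1-one | O=C1C=CC(C)(C)[C@@H](B2OC(C)(C)C(C)(C)O2)C1 | intermediate
3 | (5S)-5-hydroxy-4,4-dimethylcyclohex-2-en-1-one | O=C1C=CC(C)(C)[C@@H](O)C1 | intermediate
4 | (5S)-4,4-dimethyl-5-(triethylsilyloxy)cyclohex-2-en-1-one | O=C1C=CC(C)(C)[C@@H](O[Si](CC)(CC)CC)C1 | intermediate
5 | (5S)-2-iodo-4,4-dimethyl-5-(triethylsilyloxy)cyclohex-2-en-1-one | O=C1C(I)=CC(C)(C)[C@@H](O[Si](CC)(CC)CC)C1 | intermediate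
6 | (5S)-2-allyl-4,4-dimethyl-5-(triethylsilyloxy)cyclohex-2-en-1-one | O=C1C(CC=C)=CC(C)(C)[C@@H](O[Si](CC)(CC)CC)C1 | intermediate
7 | lithium (1R,5S)-2-allyl-1-{[(4-methoxybenzyl)oxy]methyl}-4,4-dimethyl-5-(triethylsilyloxy)cyclohex-2-en-1-olate | [Li]O[C@@]1(COCc2ccc(OC)cc2)C(CC=C)=CC(C)(C)[C@@H](O[Si](CC)(CC)CC)C1 | intermediate
8 | (1R,5S)-2-allyl-1-{[(4-methoxybenzyl)oxy]methyl}-4,4-dimethylcyclohex-2-ene-1,5-diol (hydroxyls cis) | O[C@@]1(COCc2ccc(OC)cc2)C(CC=C)=CC(C)(C)[C@@H](O)C1 | intermediate
9 | (1S,5R)-6-allyl-5-{[(4-methoxybenzyl)oxy]methyl}-8,8-dimethyl-2,4-dioxabicyclo[3.3.1]non-6-ene (cyclic formal of 8) | C1O[C@@]2(COCc3ccc(OC)cc3)C(CC=C)=CC(C)(C)[C@@H](O1)C2 | intermediate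
10 | ring-opened methylene-oxonium ion of 9 with the tertiary oxygen bound to SnCl4 (zwitterion) | C=[O+][C@H]1C[C@](O[Sn-](Cl)(Cl)(Cl)Cl)(COCc2ccc(OC)cc2)C(CC=C)=CC1(C)C | intermediate
11 | 2-allyl-8,8-dimethyl-6-oxabicyclo[3.2.1]oct-2-yl cation with the C3 stannate alkoxide and CH2OPMB group still on C3 | C=CC[C+]1[C@@](O[Sn-](Cl)(Cl)(Cl)Cl)(COCc2ccc(OC)cc2)C[C@@H]2OC[C@H]1C2(C)C | intermediate
12 | (1S,2S,5S)-2-allyl-2-{[(4-methoxybenzyl)oxy]methyl}-8,8-dimethyl-6-oxabicyclo[3.2.1]octan-3-one | COc1ccc(COC[C@@]2(CC=C)C(=O)C[C@@H]3OC[C@H]2C3(C)C)cc1 | intermediate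
13 | (1S,2S,5S)-2-allyl-2-(hydroxymethyl)-8,8-dimethyl-6-oxabicyclo[3.2.1]octan-3-one | OC[C@@]1(CC=C)C(=O)C[C@@H]2OC[C@H]1C2(C)C | intermediate
14 | (2E)-4-[(1S,2S,5S)-2-(hydroxymethyl)-8,8-dimethyl-3-oxo-6-oxabicyclo[3.2.1]octan-2-yl]but-2-enal | OC[C@@]1(C/C=C/C=O)C(=O)C[C@@H]2OC[C@H]1C2(C)C | intermediate
15 | {(1S,2S,5S)-2-[(1E,3E)-4-(acryloyloxy)buta-1,3-dien-1-yl]-8,8-dimethyl-3-oxo-6-oxabicyclo[3.2.1]octan-2-yl}methyl acrylate | C=CC(=O)OC[C@@]1(/C=C/C=C/OC(=O)C=C)C(=O)C[C@@H]2OC[C@H]1C2(C)C | intermediate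
16 | 8,8-dimethyl-1',3-dioxo-5',6'-didehydro-octahydro-1'H-spiro[6-oxabicyclo[3.2.1]octane-2,4'-isochromen]-7'-yl acrylate (cis-fused lactone, acryloyloxy cis to the spiro carbon) | C=CC(=O)O[C@H]1C=C[C@@H]2[C@H](C1)C(=O)OC[C@]21C(=O)C[C@@H]2OC[C@H]1C2(C)C | intermediate
17 | tert-butyl 2-[8,8-dimethyl-1',3-dioxo-5',6'-didehydro-octahydro-1'H-spiro[6-oxabicyclo[3.2.1]octane-2,4'-isochromen]-7'-yl]acrylate (side chain trans to the spiro carbon) | C=C(C(=O)OC(C)(C)C)[C@@H]1C=C[C@@H]2[C@H](C1)C(=O)OC[C@]21C(=O)C[C@@H]2OC[C@H]1C2(C)C | intermediate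
18 | 2-[8,8-dimethyl-1',3-dioxo-5',6'-didehydro-octahydro-1'H-spiro[6-oxabicyclo[3.2.1]octane-2,4'-isochromen]-7'-yl]acrylic acid | C=C(C(=O)O)[C@@H]1C=C[C@@H]2[C@H](C1)C(=O)OC[C@]21C(=O)C[C@@H]2OC[C@H]1C2(C)C | intermediate
19 | (2R)-2-[8,8-dimethyl-1',3-dioxo-5',6'-didehydro-octahydro-1'H-spiro[6-oxabicyclo[3.2.1]octane-2,4'-isochromen]-7'-yl]propanoic acid | C[C@@H](C(=O)O)[C@@H]1C=C[C@@H]2[C@H](C1)C(=O)OC[C@]21C(=O)C[C@@H]2OC[C@H]1C2(C)C | intermediate
20 | CNP0152427.1, (2R)-2-[(1S,2S,4a'R,5S,7'R,8a'S)-8,8-dimethyl-1',3-dioxooctahydro-1'H-spiro[6-oxabicyclo[3.2.1]octane-2,4'-isochromen]-7'-yl]propanoic acid | C[C@@H](C(=O)O)[C@@H]1CC[C@@H]2[C@H](C1)C(=O)OC[C@]21C(=O)C[C@@H]2OC[C@H]1C2(C)C | target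

**Step count and risks**

Total step count: 15. Longest linear sequence: 15 steps (1 to 20).

Step 7 (key step). What may go wrong: the acetal may open at the secondary oxygen so that the tertiary allylic C–O bond ionises, or cation 11 may be diverted by hydride shift from the allylic CH2 or by proton loss before the alkoxymethyl group migrates. The fallback uses known chemistry, sets out from 1 and comes back at 12. Copper-catalysed enantioselective conjugate addition of [isopropoxy(dimethyl)silyl]methylmagnesium chloride to 1, with trapping of the enolate by allyl bromide, would give trans-6-allyl-5-{[isopropoxy(dimethyl)silyl]methyl}-4,4-dimethylcyclohex-2-en-1-one F1. LDA deprotonates its only enolisable position, and alkylation with 4-methoxybenzyl chloromethyl ether anti to the silylmethyl group would give the quaternary ketone F2. Tamao oxidation (KF, KHCO3, H2O2) would free the hydroxymethyl enone F3, whose alcohol closes the oxolane directly by base-mediated intramolecular oxa-Michael addition to the enone, giving 12.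

Step 11. What may go wrong: reaction through the exo mode (trans ring fusion), addition of the diene to the other face of the spiro centre, or polymerisation of the acrylates. The fallback sets out from 14 and comes back at 17. Esterification of the alcohol with propiolic acid (carbodiimide) and acetylation of the dienol (Ac2O, Et3N, DMAP) would give the propiolate dienyl acetate F4. Its alkyne dienophile should cyclise at lower temperature and creates only one ring-junction CH, giving the cyclohexa-1,4-diene lactone F5. Copper hydride conjugate reduction of the unsaturated lactone, with protonation of the enolate on the face away from the spiro substituents, would give the cis-fused acetate F6, the acetate analogue of 16, which enters step 12 and gives 17.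

Step 12. What may go wrong: coupling at the hindered allyl terminus, β-hydride elimination of the allylpalladium intermediate to a cyclohexadiene, or slow transmetalation of the electron-poor stannane with loss of configuration through return of the carboxylate. The fallback sets out from 16 and comes back at 18. Palladium-catalysed allyl–alkenyl coupling of 16 with isopropenylboronic acid pinacol ester (electron-rich partner, same net inversion) would give the isopropenyl compound F7. Allylic oxidation of its methyl group (SeO2, tert-butyl hydroperoxide) would give the 2-substituted acrolein F8, and Pinnick oxidation (NaClO2, NaH2PO4, 2-methylbut-2-ene) would give the acid 18.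

Further compounds
F1 | step 7 | trans-6-allyl-5-{[isopropoxy(dimethyl)silyl]methyl}-4,4-dimethylcyclohex-2-en-1-one | O=C1C=CC(C)(C)[C@H](C[Si](C)(C)OC(C)C)[C@H]1CC=C
F2 | step 7 | 6-allyl-5-{[isopropoxy(dimethyl)silyl]methyl}-6-{[(4-methoxybenzyl)oxy]methyl}-4,4-dimethylcyclohex-2-en-1-one (allyl cis to the silylmethyl group) | O=C1C=CC(C)(C)[C@H](C[Si](C)(C)OC(C)C)[C@@]1(CC=C)COCc2ccc(OC)cc2
F3 | step 7 | 6-allyl-5-(hydroxymethyl)-6-{[(4-methoxybenzyl)oxy]methyl}-4,4-dimethylcyclohex-2-en-1-one | O=C1C=CC(C)(C)[C@H](CO)[C@@]1(CC=C)COCc2ccc(OC)cc2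
F4 | step 11 | {(1S,2S,5S)-2-[(1E,3E)-4-acetoxybuta-1,3-dien-1-yl]-8,8-dimethyl-3-oxo-6-oxabicyclo[3.2.1]octan-2-yl}methyl propiolate | C#CC(=O)OC[C@@]1(/C=C/C=C/OC(C)=O)C(=O)C[C@@H]2OC[C@H]1C2(C)C
F5 | step 11 | 8,8-dimethyl-1',3-dioxo-5',6',8',8a'-tetradehydro-octahydro-1'H-spiro[6-oxabicyclo[3.2.1]octane-2,4'-isochromen]-7'-yl acetate (cyclohexa-1,4-diene lactone) | CC(=O)O[C@H]1C=C[C@@H]2C(=C1)C(=O)OC[C@]21C(=O)C[C@@H]2OC[C@H]1C2(C)C
F6 | step 11 | 8,8-dimethyl-1',3-dioxo-5',6'-didehydro-octahydro-1'H-spiro[6-oxabicyclo[3.2.1]octane-2,4'-isochromen]-7'-yl acetate (cis-fused, acetate analogue of 16) | CC(=O)O[C@H]1C=C[C@@H]2[C@H](C1)C(=O)OC[C@]21C(=O)C[C@@H]2OC[C@H]1C2(C)C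
F7 | step 12 | 7'-isopropenyl-8,8-dimethyl-5',6'-didehydro-octahydro-1'H-spiro[6-oxabicyclo[3.2.1]octane-2,4'-isochromene]-1',3-dione | C=C(C)[C@@H]1C=C[C@@H]2[C@H](C1)C(=O)OC[C@]21C(=O)C[C@@H]2OC[C@H]1C2(C)C
F8 | step 12 | 2-[8,8-dimethyl-1',3-dioxo-5',6'-didehydro-octahydro-1'H-spiro[6-oxabicyclo[3.2.1]octane-2,4'-isochromen]-7'-yl]acrylaldehyde | C=C(C=O)[C@@H]1C=C[C@@H]2[C@H](C1)C(=O)OC[C@]21C(=O)C[C@@H]2OC[C@H]1C2(C)C
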